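If the zeta run is repeated, the reading to watch is L at 3.8 h, where the zeta charge of Z, 16.0 mM, is lower than that of the gamma run.

| setting | epsilon | gamma | alpha | eta | zeta |
|---|---|---|---|---|---|
| Z | 80.0 mM | 40.0 mM | 80.0 mM | 120 mM | 16.0 mM |
| G | 200 mM | 160 mM | 100 mM | 200 mM | 40.0 mM |
| time |  |  |  |  | 3.8 h |

| run | time / h | [L] / mM |
|---|---|---|
| epsilon run | 0.22 | 0.6 |
| epsilon run | 0.66 | 3.7 |
| epsilon run | 1.3 | 17.9 |
| epsilon run | 2.0 | 38.0 |
| epsilon run | 2.8 | 54.0 |
| epsilon run | 3.8 | 61.9 |
| gamma run | 0.22 | 0.3 |
| gamma run | 0.66 | 0.6 |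
| gamma run | 1.3 | 3.8 |
| gamma run | 2.0 | 8.8 |
| gamma run | 2.8 | 14.4 |
| gamma run | 3.8 | 20.3 |
| alpha run | 0.22 | 0 |
| alpha run | 0.66 | 1.1 |
| alpha run | 1.3 | 5.6 |
| alpha run | 2.0 | 11.9 |
| alpha run | 2.8 | 21.8 |
| alpha run | 3.8 | 32.5 |
| eta run | 0.22 | 0 |
| eta run | 0.66 | 9.5 |
| eta run | 1.3 | 41.9 |
| eta run | 2.0 | 77.2 |
| eta run | 2.8 | 92.3 |
| eta run | 3.8 | 95.9 |

(each reading ± 0.4 mM)

* the exponent of [G] in the starting rate at the charge of the epsilon run (at the point where two percent of the Z have become L)
* the exponent of [Z] in the starting rate at the charge of the epsilon run (at the point where two percent of the Z have become L) (one fixed amount of L, the same in the runs compared)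
* L in the zeta run at 3.8 h, as a share of the Z charged

- Overall: Z + G -> L.
- Constant volume, constant temperature.
- An order is taken over about fifteen percent of the charge, up and down.

The steep stretch of the epsilon run looks like autocatalysis, L making L, with L growing exponentially at a reading of

2.46 h⁻¹

Taking that growth rate as proportional to [Z][G] gives the loop number, the growth rate at a flask's charge times its elapsed time. For the zeta run at 3.8 h:

0.374

This is below one, so in the zeta run the loop is a correction to whatever first seeds L. Two extreme seeds can be solved in the head, both scaled from the gamma run by [Z][G]. The gamma growth rate on the same scaling is 0.985 h⁻¹.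

A steady seed, read from 0.6 mM at 0.66 h in the gamma run (scatter 0.4 mM), gives 0.645 mM h⁻¹ there. Scaled to the zeta run, with the correction factor one plus half the loop number:

0.291 mM, or 1.82 % of the Z.

A seed that keeps ramping makes L grow as time squared, so the 8.8 mM read at 2.0 h in the gamma run carries over by [Z][G] and by the square of the time:

[L] = 3.18 mM, or 19.9 % of the Z.

The ramp does not last in the gamma run, where [L] over time squared at 3.8 h is 0.639 of its value at 2.0 h, yet the steady seed rests on one early, noisy reading. My estimate is therefore the geometric mean, 0.962 mM, or 6.01 %.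

The forecast gives 0.9 for G, 1 for Z and 3.5 % for the zeta run, lower than my estimate, and adds: “This is a long extrapolation.”

    Z ⇌ Q + J (0.5724 h⁻¹, 30.82 M⁻¹ h⁻¹)
    Q + G → L (1.577 M⁻¹ h⁻¹)
    L → Xo (0.05976 h⁻¹)
    Z + G + L → 2 L (178.6 M⁻² h⁻¹)

The orders come out at 0.78 in G and 0.79 in Z, and the zeta run reaches 10.2 %, above the steady seed and below the ramp. In the zeta run Z opened to Q and J from the start and Q took up G to give L, while Z + G + L ran beside that through a reckoned loop number of 0.374. The gamma run reached a quarter of its Z as L at 2.19 h, already a loop number of 2.16, higher than the zeta run's over 3.8 h.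

The numbers in the tables were computed from invented constants; the scatter is artificial.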